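Numbering follows the bicyclo[3.3.1]nonane core (C1 prenylated bridgehead, C5 geranylated bridgehead, C8 gem-dimethyl carbon, C9 bridging ketone). Ring B (C1, C8, C7, C6, C5, C9) is read as a disguised cyclohexane-1,3-dione: C9 and the latent carbonyl C8 flank C1. A Claisen disconnection of C1–C9 leads to (E)-geranylacetone (C1, C8, C7 with its geranyl group) and methyl acrylate (C6, C5, C9). In one operation a Michael addition joins C7 to C6 and the C1 enolate closes ring B onto the ester carbon C9. Carbonyl transposition, C5 geranylation, methyl cuprate addition, Effenberger annulation of ring A, enantiomer-selecting bridgehead prenylation and C3 aroylation finish the synthesis.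

Key step: step 1

Remarks on the chemistry:
- Geranyl = (2E)-3,7-dimethylocta-2,6-dien-1-yl; prenyl = 3-methylbut-2-en-1-yl; ring A = C1–C5 plus C9.
- Isomerically pure (E)-geranylacetone is assumed to be purchased.
- Compounds 3–15 are racemic. For 14 and 15 the SMILES shows the enantiomer that is carried on.
- Enantiomer selection in step 8 is assumed by analogy with the all-prenyl series. The hand of the base with which the drawn enantiomer of 15 reacts faster is found by trial.

Step 1
Reactants: 1 (E)-geranylacetone; 2 methyl acrylate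
Product: 4 4-geranylcyclohexane-1,3-dione (racemic), via keto ester 3 (not isolated)
Conditions: t-BuOK (2.2 equiv), THF, 0 °C; slow addition of 2, 0 °C to rt; then 1 M HCl
Reagents that add atoms: none
Why: t-BuOK equilibrates the enolates of 1 and the more substituted C7 enolate adds to 2 (Michael addition, C7–C6 bond) to give 3; after proton transfer the methyl (C1) enolate of 3 attacks the ester carbonyl C9 (Claisen condensation of the Dieckmann type), which forms the C1–C9 bond and closes ring B. The closest known reaction type is the consecutive Michael–Claisen [3+3] synthesis of 4-substituted cyclohexane-1,3-diones from substituted acetones and acrylates under thermodynamic enolate conditions. Ring B closes in the 6-(enolexo)-exo-trig mode, and loss of methoxide followed by deprotonation of the new 1,3-dione at C1 makes the closure irreversible. The only stereocentre, C7, is formed racemic and remains epimerisable as long as C8 is a carbonyl, so nothing controls it here; it is fixed relative to C5 and C1 in step 6 and its absolute sense is selected in step 8. The step needs Michael addition at C7 and not at C1, and mono-addition: reversible enolate formation with t-BuOK in THF favours the more substituted and more nucleophilic C7 enolate, and slow addition of 2 to the pre-formed enolate limits double addition and acrylate polymerisation.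

Step 2
Reactants: 4 4-geranylcyclohexane-1,3-dione
Product: 5 3-methoxy-6-geranylcyclohex-2-en-1-one (racemic)
Conditions: HC(OMe)3, MeOH, TsOH·H2O (cat.), rt
Reagents that add atoms: trimethyl orthoformate, COC(OC)OC
Why: Acid-catalysed enol etherification of the cyclic 1,3-dione (vinylogous ester formation) should take place mainly at the less hindered carbonyl C9, remote from the C7 substituent, so that C8 stays as the ketone; the minor 4-geranyl regioisomer is removed by chromatography.

Step 3
Reactants: 5 3-methoxy-6-geranylcyclohex-2-en-1-one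
Product: 7 3-methyl-4-geranylcyclohex-2-en-1-one (racemic), via tertiary lithium alkoxide 6 (not isolated)
Conditions: MeLi, THF, −78 °C; then 1 M HCl, THF, 0 °C to rt
Reagents that add atoms: methyllithium, [Li]C
Why: Stork–Danheiser carbonyl transposition: MeLi adds 1,2 to the C8 ketone of the vinylogous ester, and acid hydrolysis of the enol ether with loss of water returns the ketone to C9, places the first methyl group on C8 and takes C7 out of the α-position so that it no longer epimerises.

Step 4
Reactants: 7 3-methyl-4-geranylcyclohex-2-en-1-one; 8 geranyl bromide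
Product: 10 4,6-digeranyl-3-methylcyclohex-2-en-1-one (racemic cis/trans mixture), via lithium dienolate 9 (not isolated)
Conditions: LiN(i-Pr)2 (LDA), THF, −78 °C; then 8, −78 to 0 °C
Reagents that add atoms: none
Why: Kinetic α′-deprotonation of the enone at C5 gives the cross-conjugated enolate 9, which is alkylated by the allylic bromide (enolate SN2 alkylation); the C5 configuration is irrelevant because C5 is enolised again in step 6.

Step 5
Reactants: 10 4,6-digeranyl-3-methylcyclohex-2-en-1-one
Product: 11 [(4,6-digeranyl-3,3-dimethylcyclohex-1-en-1-yl)oxy]trimethylsilane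
Conditions: MeMgBr, CuBr·SMe2 (cat.), TMSCl, HMPA, THF, −78 to −40 °C; Et3N, non-aqueous work-up
Reagents that add atoms: methylmagnesium bromide, C[Mg]Br; chlorotrimethylsilane, C[Si](C)(C)Cl
Why: Copper-catalysed, TMSCl-accelerated conjugate addition of the methyl Grignard reagent to the β,β-disubstituted enone installs the second C8 methyl group and traps the enolate regiospecifically as the C9–C1 silyl enol ether.

Step 6
Reactants: 11 [(4,6-digeranyl-3,3-dimethylcyclohex-1-en-1-yl)oxy]trimethylsilane; 12 malonyl dichloride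
Product: 14 rac-5,7-digeranyl-4-hydroxy-8,8-dimethylbicyclo[3.3.1]non-3-ene-2,9-dione (7-exo), via keto acid chloride 13 (not isolated)
Conditions: Et2O, −20 °C to rt; then KOH, BnEt3NCl, H2O, rt; dilute HCl
Reagents that add atoms: none
Why: Effenberger cyclisation: the silyl enol ether is C-acylated at C1 to give 13, whose second acid chloride acylates C5 through the C9 enol and closes ring A; both new bonds are axial on chair ring B and anti to the equatorial C7 geranyl group, which sets the quaternary C5 (and the forced bridgehead C1) relative to C7 as the 7-exo isomer.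

Step 7
Reactants: 14 rac-5,7-digeranyl-4-hydroxy-8,8-dimethylbicyclo[3.3.1]non-3-ene-2,9-dione
Product: 15 rac-5,7-digeranyl-4-methoxy-8,8-dimethylbicyclo[3.3.1]non-3-ene-2,9-dione
Conditions: Me2SO4, K2CO3, acetone, reflux
Reagents that add atoms: dimethyl sulfate, COS(=O)(=O)OC
Why: O-Methylation of the vinylogous acid with a hard electrophile gives the vinylogous ester, which masks the acidic enol and permits bridgehead metalation; the C2-methoxy regioisomer is separated and returned to 14 by hydrolysis.

Step 8
Reactants: 15 rac-5,7-digeranyl-4-methoxy-8,8-dimethylbicyclo[3.3.1]non-3-ene-2,9-dione; 16 prenyl bromide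
Product: 18 5,7-digeranyl-4-methoxy-8,8-dimethyl-1-prenylbicyclo[3.3.1]non-3-ene-2,9-dione (single enantiomer), via bridgehead organolithium 17 (not isolated)
Conditions: dilithium amide of N,N′-bis(1-phenylethyl)-1,2-diphenylethane-1,2-diamine (0.5 equiv, made with n-BuLi; all-like diastereomer, its enantiomer chosen to give 18), LiCl, THF, −100 °C; then 16, −100 to −78 °C; run to less than half conversion
Reagents that add atoms: none
Why: Kinetic resolution by bridgehead lithiation: the chiral bis-lithium amide should remove the C1–H (α to the C2 and C9 carbonyls) of one enantiomer of 15 faster, and the configurationally fixed organolithium 17 is alkylated by prenyl bromide with retention, so the absolute configuration at C1, C5 and C7 is fixed by enantiomer selection; the unreacted enantiomer of 15 is removed by chromatography.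

Step 9
Reactants: 19 3,4-dihydroxybenzoic acid
Product: 21 3,4-bis(tert-butyldimethylsilyloxy)benzoic acid, via tris-silylated ester 20 (not isolated)
Conditions: TBSCl (3.5 equiv), imidazole, DMF, rt; then K2CO3, MeOH/THF/H2O, rt; citric acid
Reagents that add atoms: tert-butyldimethylsilyl chloride, CC(C)(C)[Si](C)(C)Cl
Why: Exhaustive silylation of both phenols and the acid, followed by selective solvolysis of the labile silyl ester, leaves the two aryl silyl ethers (silyl protection and selective deprotection).

Step 10
Reactants: 21 3,4-bis(tert-butyldimethylsilyloxy)benzoic acid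
Product: 22 3,4-bis(tert-butyldimethylsilyloxy)benzoyl chloride
Conditions: (COCl)2, DMF (cat.), CH2Cl2, 0 °C to rt; used crude
Reagents that add atoms: oxalyl chloride, ClC(=O)C(=O)Cl
Why: Acid chloride formation through the Vilsmeier-type chloroiminium species runs under conditions that the aryl silyl ethers tolerate.

Step 11
Reactants: 18 5,7-digeranyl-4-methoxy-8,8-dimethyl-1-prenylbicyclo[3.3.1]non-3-ene-2,9-dione; 22 3,4-bis(tert-butyldimethylsilyloxy)benzoyl chloride
Product: 24 3-[3,4-bis(tert-butyldimethylsilyloxy)benzoyl]-5,7-digeranyl-4-methoxy-8,8-dimethyl-1-prenylbicyclo[3.3.1]non-3-ene-2,9-dione, via C3 vinyllithium 23 (not isolated)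
Conditions: lithium 2,2,6,6-tetramethylpiperidide (from the amine and n-BuLi), THF, −78 °C; then 22, −78 °C
Reagents that add atoms: none
Why: With C1 blocked, the hindered amide base lithiates the vinylic C3–H of the β-methoxy enone, and the vinyllithium 23 is C-acylated by the acid chloride (directed vinylic lithiation and acylation).

Step 12
Reactants: 24 3-[3,4-bis(tert-butyldimethylsilyloxy)benzoyl]-5,7-digeranyl-4-methoxy-8,8-dimethyl-1-prenylbicyclo[3.3.1]non-3-ene-2,9-dione
Product: 25 (1S,5S,7R)-3-(3,4-dihydroxybenzoyl)-5,7-digeranyl-4-hydroxy-8,8-dimethyl-1-prenylbicyclo[3.3.1]non-3-ene-2,9-dione (CNP0125932.1)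
Conditions: LiOH, degassed 1,4-dioxane/H2O, 90 °C, argon; then dilute HCl to pH 4, 0 °C
Reagents that add atoms: lithium hydroxide, [Li+].[OH-]
Why: Hydroxide should cleave the doubly activated vinylogous methyl ester by conjugate addition–elimination at C4 and remove both aryl silyl ethers by attack at silicon, while the product sits protected as its enolate/phenolate and no stereocentre is touched.

Compound list
1 | (E)-geranylacetone, (5E)-6,10-dimethylundeca-5,9-dien-2-one | CC(=O)CC/C=C(\C)CCC=C(C)C | starting material
2 | methyl acrylate | C=CC(=O)OC | starting material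
3 | methyl (6E)-4-acetyl-7,11-dimethyldodeca-6,10-dienoate (racemic Michael adduct, not isolated) | COC(=O)CCC(C(C)=O)C/C=C(\C)CCC=C(C)C | intermediate
4 | 4-geranylcyclohexane-1,3-dione (racemic, keto–enol mixture) | O=C1CC(=O)C(C/C=C(\C)CCC=C(C)C)CC1 | intermediate
5 | 3-methoxy-6-geranylcyclohex-2-en-1-one (racemic) | COC1=CC(=O)C(C/C=C(\C)CCC=C(C)C)CC1 | intermediate
6 | lithium 3-methoxy-1-methyl-6-geranylcyclohex-2-en-1-olate (not isolated) | COC1=CC(C)(O[Li])C(C/C=C(\C)CCC=C(C)C)CC1 | intermediate
7 | 3-methyl-4-geranylcyclohex-2-en-1-one (racemic) | CC1=CC(=O)CCC1C/C=C(\C)CCC=C(C)C | intermediate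
8 | geranyl bromide, (2E)-1-bromo-3,7-dimethylocta-2,6-diene | BrC/C=C(\C)CCC=C(C)C | starting material
9 | lithium 4-geranyl-5-methylcyclohexa-1,5-dien-1-olate (not isolated) | [Li]OC1=CCC(C/C=C(\C)CCC=C(C)C)C(C)=C1 | intermediate
10 | 4,6-digeranyl-3-methylcyclohex-2-en-1-one (racemic, cis/trans mixture at C4/C6) | CC1=CC(=O)C(C/C=C(\C)CCC=C(C)C)CC1C/C=C(\C)CCC=C(C)C | intermediate
11 | [(4,6-digeranyl-3,3-dimethylcyclohex-1-en-1-yl)oxy]trimethylsilane (racemic diastereomer mixture) | C[Si](C)(C)OC1=CC(C)(C)C(C/C=C(\C)CCC=C(C)C)CC1C/C=C(\C)CCC=C(C)C | intermediate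
12 | malonyl dichloride | ClC(=O)CC(=O)Cl | starting material
13 | 3-(3,5-digeranyl-2,2-dimethyl-6-oxocyclohexyl)-3-oxopropanoyl chloride (not isolated) | O=C(Cl)CC(=O)C1C(=O)C(C/C=C(\C)CCC=C(C)C)CC(C/C=C(\C)CCC=C(C)C)C1(C)C | intermediate
14 | rac-5,7-digeranyl-4-hydroxy-8,8-dimethylbicyclo[3.3.1]non-3-ene-2,9-dione, C7 geranyl exo (trans to the C2–C4 bridge); enantiomer carried on is shown | CC(C)=CCC/C(C)=C/C[C@@H]1C[C@]2(C/C=C(\C)CCC=C(C)C)C(=O)[C@@H](C(=O)C=C2O)C1(C)C | intermediate
15 | rac-5,7-digeranyl-4-methoxy-8,8-dimethylbicyclo[3.3.1]non-3-ene-2,9-dione; enantiomer that reacts in step 8 is shown | CC(C)=CCC/C(C)=C/C[C@@H]1C[C@]2(C/C=C(\C)CCC=C(C)C)C(=O)[C@@H](C(=O)C=C2OC)C1(C)C | intermediate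
16 | prenyl bromide, 1-bromo-3-methylbut-2-ene | BrCC=C(C)C | starting material
17 | C1 (bridgehead) lithio derivative of the reacting enantiomer of 15 (not isolated) | CC(C)=CCC/C(C)=C/C[C@@H]1C[C@]2(C/C=C(\C)CCC=C(C)C)C(=O)[C@@]([Li])(C(=O)C=C2OC)C1(C)C | intermediate
18 | 5,7-digeranyl-4-methoxy-8,8-dimethyl-1-prenylbicyclo[3.3.1]non-3-ene-2,9-dione, configuration as in 25 | CC(C)=CCC/C(C)=C/C[C@@H]1C[C@]2(C/C=C(\C)CCC=C(C)C)C(=O)[C@@](CC=C(C)C)(C(=O)C=C2OC)C1(C)C | intermediate
19 | 3,4-dihydroxybenzoic acid | OC(=O)c1ccc(O)c(O)c1 | starting material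
20 | tert-butyldimethylsilyl 3,4-bis(tert-butyldimethylsilyloxy)benzoate (not isolated) | CC(C)(C)[Si](C)(C)OC(=O)c1ccc(O[Si](C)(C)C(C)(C)C)c(O[Si](C)(C)C(C)(C)C)c1 | intermediate
21 | 3,4-bis(tert-butyldimethylsilyloxy)benzoic acid | OC(=O)c1ccc(O[Si](C)(C)C(C)(C)C)c(O[Si](C)(C)C(C)(C)C)c1 | intermediate
22 | 3,4-bis(tert-butyldimethylsilyloxy)benzoyl chloride | O=C(Cl)c1ccc(O[Si](C)(C)C(C)(C)C)c(O[Si](C)(C)C(C)(C)C)c1 | intermediate
23 | C3 lithio derivative of 18 (not isolated) | CC(C)=CCC/C(C)=C/C[C@@H]1C[C@]2(C/C=C(\C)CCC=C(C)C)C(=O)[C@@](CC=C(C)C)(C(=O)C([Li])=C2OC)C1(C)C | intermediate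
24 | 3-[3,4-bis(tert-butyldimethylsilyloxy)benzoyl]-5,7-digeranyl-4-methoxy-8,8-dimethyl-1-prenylbicyclo[3.3.1]non-3-ene-2,9-dione, configuration as in 25 | CC(C)=CCC/C(C)=C/C[C@@H]1C[C@]2(C/C=C(\C)CCC=C(C)C)C(=O)[C@@](CC=C(C)C)(C(=O)C(C(=O)c3ccc(O[Si](C)(C)C(C)(C)C)c(O[Si](C)(C)C(C)(C)C)c3)=C2OC)C1(C)C | intermediate
25 | (1S,5S,7R)-3-(3,4-dihydroxybenzoyl)-5,7-digeranyl-4-hydroxy-8,8-dimethyl-1-prenylbicyclo[3.3.1]non-3-ene-2,9-dione (CNP0125932.1) | CC(C)=CCC/C(C)=C/C[C@@H]1C[C@]2(C/C=C(\C)CCC=C(C)C)C(=O)[C@@](CC=C(C)C)(C(=O)C(C(=O)c3ccc(O)c(O)c3)=C2O)C1(C)C | target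

Total step count: 12. Longest linear sequence: 10 (steps 1–8, 11, 12); steps 9 and 10 prepare the aroyl chloride.

Steps most likely to fail

1. Step 6. O-Acylation to pyranone-type enol lactones, oligomerisation of the diacid chloride and addition of HCl to the trisubstituted alkenes may consume material before the second C-acylation at the hindered C5 occurs. The fallback builds ring A by C-alkylation/C-acylation and brings in the missing oxygen afterwards; it sets out from 11 and returns at 14. Mild hydrolysis of 11 (citric acid, THF/H2O) gives 2,4-digeranyl-5,5-dimethylcyclohexan-1-one F1. Pyrrolidine (TsOH cat., benzene, water separator) converts it into the less substituted enamine 1-(4,6-digeranyl-3,3-dimethylcyclohex-1-en-1-yl)pyrrolidine F2. Acryloyl chloride in refluxing benzene, followed by aqueous work-up, effects the enamine α,α′-annulation to 5,7-digeranyl-8,8-dimethylbicyclo[3.3.1]nonane-4,9-dione F3, again anti to the C7 geranyl group; should the acyl carbon end up on C1, the isomeric 2,9-dione converges in the same way. 2-Iodoxybenzoic acid in DMSO at 70 °C dehydrogenates F3 to the enone 5,7-digeranyl-8,8-dimethylbicyclo[3.3.1]non-2-ene-4,9-dione F4. H2O2/NaOH in MeOH epoxidises only the electron-poor alkene to the 2,3-epoxy-4,9-dione F5. Pd(PPh3)4/dppe in toluene isomerises this α,β-epoxy ketone to the β-diketone 14.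

2. Step 8. The chiral base may discriminate the two enantiomers insufficiently, or lithiate C3 in competition with the bridgehead. The fallback replaces kinetic resolution by physical resolution; it sets out from 15 and returns at 18. Racemic 15 is prenylated with LiN(i-Pr)2 and 16 (THF, −78 °C), which gives 18 together with its mirror image, the enantiomer of 18 F6. The racemate is separated by preparative HPLC on a cellulose tris(3,5-dimethylphenylcarbamate) stationary phase and 18 is carried on.

3. Step 1. Michael addition through the methyl-side enolate, double Michael addition or polymerisation of the acrylate may erode the annulation. The fallback fixes the site of C–C bond formation with an acetoacetate; it sets out from 8 and 2 and returns at 3, and from there at 4. Methyl acetoacetate is alkylated with 8 (K2CO3, acetone) to methyl 2-geranylacetoacetate F7. Its Michael addition to 2 (DBU cat., MeCN) gives dimethyl 2-acetyl-2-geranylpentanedioate F8. Krapcho dealkoxycarbonylation (LiCl, wet DMSO, 150 °C) removes the ester on the quaternary carbon and gives 3, which is closed to 4 with t-BuOK in THF by the same Claisen condensation of C1 onto C9.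

Further compounds
F1 | step 6 | 2,4-digeranyl-5,5-dimethylcyclohexan-1-one (racemic diastereomer mixture) | O=C1CC(C)(C)C(C/C=C(\C)CCC=C(C)C)CC1C/C=C(\C)CCC=C(C)C
F2 | step 6 | 1-(4,6-digeranyl-3,3-dimethylcyclohex-1-en-1-yl)pyrrolidine | C1CCN(C1)C2=CC(C)(C)C(C/C=C(\C)CCC=C(C)C)CC2C/C=C(\C)CCC=C(C)C
F3 | step 6 | rac-5,7-digeranyl-8,8-dimethylbicyclo[3.3.1]nonane-4,9-dione (7-exo; one enantiomer shown) | CC(C)=CCC/C(C)=C/C[C@@H]1C[C@]2(C/C=C(\C)CCC=C(C)C)C(=O)[C@@H](CCC2=O)C1(C)C
F4 | step 6 | rac-5,7-digeranyl-8,8-dimethylbicyclo[3.3.1]non-2-ene-4,9-dione (one enantiomer shown) | CC(C)=CCC/C(C)=C/C[C@@H]1C[C@]2(C/C=C(\C)CCC=C(C)C)C(=O)[C@@H](C=CC2=O)C1(C)C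
F5 | step 6 | rac-2,3-epoxy-5,7-digeranyl-8,8-dimethylbicyclo[3.3.1]nonane-4,9-dione (epoxide face not assigned; one enantiomer shown) | CC(C)=CCC/C(C)=C/C[C@@H]1C[C@]2(C/C=C(\C)CCC=C(C)C)C(=O)[C@@H](C3OC3C2=O)C1(C)C
F6 | step 8 | enantiomer of 18 | CC(C)=CCC/C(C)=C/C[C@H]1C[C@@]2(C/C=C(\C)CCC=C(C)C)C(=O)[C@](CC=C(C)C)(C(=O)C=C2OC)C1(C)C
F7 | step 1 | methyl 2-geranylacetoacetate, methyl (4E)-2-acetyl-5,9-dimethyldeca-4,8-dienoate (racemic) | COC(=O)C(C/C=C(\C)CCC=C(C)C)C(C)=O
F8 | step 1 | dimethyl 2-acetyl-2-geranylpentanedioate (racemic) | COC(=O)CCC(C/C=C(\C)CCC=C(C)C)(C(C)=O)C(=O)OC
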